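The synthesis rests on cutting the oxepine ring between C3 of the pyranone (ring C) and the adjacent CH2. The C5 bridge CH2–C(O)=CMe2 is a 2-oxyallyl unit held between two nucleophilic atoms in a 1,5-relationship: O2' of ring B and C3, the carbon alpha to the later C2. The key step exploits this. Under Pd(0), 2-hydroxy-4,5-dimethoxyacetophenone adds twice to a tertiary propargylic carbonate: oxygen at the central carbon, then the methyl-ketone carbon at the CH2 terminus of the resulting π-allyl. This closes the seven-membered ring with the tetrasubstituted enol ether in place. Ring A arrives as an O-prenyl chromene aldehyde. A final thermal cascade moves prenyl to C6 and closes ring C.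

Key step: step 2

Assumption: flavone numbering (O1, C2, C3, C4, C4a–C8a, ring B primed) is used for the target and its precursors. The target has no stereocentre and no alkene geometry to set. Compounds 4 and 7 are taken as purchasable; 7 is otherwise one Vilsmeier–Haack formylation away from 5-methoxyresorcinol.

Step 1
Reactants: 1 2-methylbut-3-yn-2-ol
Product: 3 methyl 2-methylbut-3-yn-2-yl carbonate, via lithium alkoxide 2 (not isolated)
Conditions: n-BuLi (1.0 equiv), THF, −78 °C; then ClCO2Me, −78 °C to rt
Reagents that add atoms: methyl chloroformate, COC(=O)Cl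
Why: Carbonate formation by O-acylation of a lithium alkoxide: one equivalent of n-BuLi removes only the O–H proton, which is far more acidic than the alkyne C–H, and the tertiary alkoxide 2 is acylated by the chloroformate; no stereocentre is formed.

Step 2
Reactants: 3 methyl 2-methylbut-3-yn-2-yl carbonate; 4 1-(2-hydroxy-4,5-dimethoxyphenyl)ethanone
Product: 6 7,8-dimethoxy-2-(propan-2-ylidene)-3,4-dihydro-1-benzoxepin-5(2H)-one, via aryloxy-π-allylpalladium cation 5 (not isolated)
Conditions: Pd2(dba)3·CHCl3 (5 mol %), dppf (12 mol %), DMSO, 100 °C, slow addition of 3 (1.3 equiv)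
Reagents that add atoms: none
Why: Proposed new method: Pd(0) ionises 3 in an SN2' sense with loss of CO2 to a cationic η3-propargyl/allenyl complex and methoxide, which deprotonates only the phenol of 4 (far more acidic than the methyl ketone), so oxygen attacks the central carbon and protonation of the palladacyclobutene gives the 2-aryloxy-π-allyl cation 5. The regenerated methoxide, strongly basic in DMSO, then forms the ketone enolate, whose carbon (later C3) attacks the CH2 terminus and closes the oxepinone in a 7-(enolendo)-exo-tet-type closure, a mode that the ring-closure rules for enolates allow. The closest known reaction type is the Tsuji-type double substitution of propargylic carbonates by O,C-bisnucleophiles such as 2-(2-hydroxyphenyl)acetates, which gives 2-alkylidenechromans; new here are the seven-membered ring and the unstabilised methyl-ketone pronucleophile. No stereocentre arises, and the new alkene has no geometry because its outer carbon carries two methyl groups. Attack at CH2 rather than CMe2 rests on the steric demand of the tertiary terminus under a wide-bite-angle diphosphine. O-allylation by the enolate oxygen or by a second phenoxide is reversible under Pd(0), whereas C-allylation is not, so the mixture should drain towards 6.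

Step 3
Reactants: 7 2,4-dihydroxy-6-methoxybenzaldehyde
Product: 9 5-hydroxy-7-methoxy-2,2-dimethyl-2H-chromene-6-carbaldehyde, via ortho-quinone methide 8 (not isolated)
Conditions: 3-methylbut-2-enal (1.5 equiv), ethylenediammonium diacetate (20 mol %), toluene, reflux
Reagents that add atoms: 3-methylbut-2-enal, CC(C)=CC=O
Why: Formal [3+3] chromene annulation: iminium-activated enal is attacked by C3, the carbon between the two free hydroxyls (the site preference known for 2,4-dihydroxybenzaldehyde itself), loss of water gives ortho-quinone methide 8, and oxa-6π electrocyclisation runs through the 4-oxygen because the 2-OH stays hydrogen-bonded to the formyl group; no stereocentre is formed.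

Step 4
Reactants: 9 5-hydroxy-7-methoxy-2,2-dimethyl-2H-chromene-6-carbaldehyde
Product: 10 7-methoxy-2,2-dimethyl-5-[(3-methylbut-2-en-1-yl)oxy]-2H-chromene-6-carbaldehyde
Conditions: prenyl bromide, K2CO3, DMF, 50 °C
Reagents that add atoms: 1-bromo-3-methylbut-2-ene (prenyl bromide), CC(C)=CCBr
Why: Williamson ether synthesis: in DMF the base breaks the hydrogen bond to the formyl group and the only free phenol is O-alkylated by the primary allylic bromide in an SN2 reaction, the ether serving both as protecting group for the later O1 and as source of the C6 prenyl group; no stereocentre is formed.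

Step 5
Reactants: 6 7,8-dimethoxy-2-(propan-2-ylidene)-3,4-dihydro-1-benzoxepin-5(2H)-one; 10 7-methoxy-2,2-dimethyl-5-[(3-methylbut-2-en-1-yl)oxy]-2H-chromene-6-carbaldehyde
Product: 12 aldol adduct 4-{hydroxy[7-methoxy-2,2-dimethyl-5-(3-methylbut-2-enyloxy)-2H-chromen-6-yl]methyl}-7,8-dimethoxy-2-(propan-2-ylidene)-3,4-dihydro-1-benzoxepin-5(2H)-one (diastereomer mixture), via lithium enolate 11 (not isolated)
Conditions: LiHMDS, THF, −78 °C; then 10, −78 °C; AcOH quench at −78 °C
Reagents that add atoms: none
Why: Directed aldol addition: ketone 6 has a single enolisable position (C4 of the benzoxepinone, the later flavone C3), its lithium enolate 11 adds to the non-enolisable aldehyde 10 with the ortho alkoxy groups helping to chelate the aldolate at low temperature, and the two new stereocentres arise without control as a diastereomer mixture of no consequence because both carbons become sp2 in steps 6 and 7.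

Step 6
Reactants: 12 aldol adduct
Product: 13 4-[7-methoxy-2,2-dimethyl-5-(3-methylbut-2-enyloxy)-2H-chromene-6-carbonyl]-7,8-dimethoxy-2-(propan-2-ylidene)-3,4-dihydro-1-benzoxepin-5(2H)-one (racemic)
Conditions: IBX (3 equiv), EtOAc, 77 °C
Reagents that add atoms: none
Why: IBX oxidation of a β-hydroxy ketone to the β-diketone, a neutral method that should stop at the diketone and leave enol ether, chromene and prenyl alkenes untouched; the one remaining stereocentre (later C3) is configurationally labile and is carried as the racemate.

Step 7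
Reactants: 13 O-prenyl diketone
Product: 18 target oxepinoflavone CNP0192589.0, via ortho-dienone 14 (not isolated), via para-dienone 15 (not isolated), via hydroxy diketone 16 (not isolated), via cyclic hemiketal 17 (not isolated)
Conditions: PhNEt2 (degassed), 200 °C, sealed tube
Reagents that add atoms: none
Why: Aromatic para-Claisen–Cope rearrangement followed by flavone cyclodehydration: the prenyl ether shifts [3,3] to the blocked ortho carbon (dienone 14), a Cope shift carries the inverted allyl group on to the only free ring carbon, para to oxygen (dienone 15), restoring the normal prenyl connectivity, tautomerisation frees phenol 16, and this phenol adds to the ring-B ketone and hemiketal 17 loses water by E1cB in the hot basic solvent, so every transient stereocentre is erased and no acid touches the enol ether.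

Compound list
1 | 2-methylbut-3-yn-2-ol | CC(C)(O)C#C | starting material
2 | lithium 2-methylbut-3-yn-2-olate | [Li+].CC(C)([O-])C#C | intermediate
3 | methyl 2-methylbut-3-yn-2-yl carbonate | COC(=O)OC(C)(C)C#C | intermediate
4 | 1-(2-hydroxy-4,5-dimethoxyphenyl)ethanone | CC(=O)c1cc(OC)c(OC)cc1O | starting material
5 | 2-(2-acetyl-4,5-dimethoxyphenoxy)-π-allylpalladium cation (drawn in its σ-allyl form, diphosphine omitted) | CC(=O)c1cc(OC)c(OC)cc1OC(C[Pd+])=C(C)C | intermediate
6 | 7,8-dimethoxy-2-(propan-2-ylidene)-3,4-dihydro-1-benzoxepin-5(2H)-one | COc1cc2OC(=C(C)C)CCC(=O)c2cc1OC | intermediate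
7 | 2,4-dihydroxy-6-methoxybenzaldehyde | COc1cc(O)cc(O)c1C=O | starting material
8 | ortho-quinone methide, 2-hydroxy-6-methoxy-3-(3-methylbut-2-enylidene)-4-oxocyclohexa-1,5-diene-1-carbaldehyde | O=CC1=C(O)C(=CC=C(C)C)C(=O)C=C1OC | intermediate
9 | 5-hydroxy-7-methoxy-2,2-dimethyl-2H-chromene-6-carbaldehyde | O=Cc1c(O)c2C=CC(C)(C)Oc2cc1OC | intermediate
10 | 7-methoxy-2,2-dimethyl-5-[(3-methylbut-2-en-1-yl)oxy]-2H-chromene-6-carbaldehyde | O=Cc1c(OCC=C(C)C)c2C=CC(C)(C)Oc2cc1OC | intermediate
11 | lithium enolate of 6 | [Li+].[O-]C1=CCC(=C(C)C)Oc2cc(OC)c(OC)cc12 | intermediate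
12 | aldol adduct of 6 and 10 (diastereomer mixture, racemic) | OC(c1c(OCC=C(C)C)c2C=CC(C)(C)Oc2cc1OC)C1CC(=C(C)C)Oc2cc(OC)c(OC)cc2C1=O | intermediate
13 | O-prenyl 1,3-diketone (racemic) | O=C(c1c(OCC=C(C)C)c2C=CC(C)(C)Oc2cc1OC)C1CC(=C(C)C)Oc2cc(OC)c(OC)cc2C1=O | intermediate
14 | ortho-dienone carrying the 1,1-dimethylallyl group on the chromene ring-fusion carbon (stereoisomer mixture) | O=C(C1=C(OC)C=C2OC(C)(C)C=CC2(C(C)(C)C=C)C1=O)C1CC(=C(C)C)Oc2cc(OC)c(OC)cc2C1=O | intermediate
15 | para-dienone carrying prenyl and H on the later C6 (stereoisomer mixture) | O=C(C1=C(OC)C(CC=C(C)C)C2=C(C=CC(C)(C)O2)C1=O)C1CC(=C(C)C)Oc2cc(OC)c(OC)cc2C1=O | intermediate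
16 | hydroxy diketone, 4-[5-hydroxy-7-methoxy-2,2-dimethyl-8-(3-methylbut-2-enyl)-2H-chromene-6-carbonyl]-7,8-dimethoxy-2-(propan-2-ylidene)-3,4-dihydro-1-benzoxepin-5(2H)-one (racemic) | O=C(c1c(O)c2C=CC(C)(C)Oc2c(CC=C(C)C)c1OC)C1CC(=C(C)C)Oc2cc(OC)c(OC)cc2C1=O | intermediate
17 | cyclic hemiketal (2-hydroxyflavanone form, stereoisomer mixture) | COc1cc2c(cc1OC)C1(O)Oc3c4c(c(CC=C(C)C)c(OC)c3C(=O)C1CC(=C(C)C)O2)OC(C)(C)C=C4 | intermediate
18 | CNP0192589.0: 5,4',5'-trimethoxy-6-prenyl-7,8-(2,2-dimethylpyrano)flavone with C3 and O2' bridged by CH2–C(=CMe2) | COc1cc2c(cc1OC)-c1oc3c4c(c(CC=C(C)C)c(OC)c3c(=O)c1CC(=C(C)C)O2)OC(C)(C)C=C4 | target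

Total step count: 7. Longest linear sequence: 5 steps (steps 3, 4, 5, 6, 7; the branch through steps 1 and 2 is equally long).

Steps most likely to fail

1. Step 2 (labelled step).
- What may go wrong: β-hydride loss from the π-allyl complex to a 2-aryloxydiene, β-hydride loss from the allenylpalladium species to the enyne, lasting capture of the π-allyl by a second phenoxide, or enolisation of the methyl ketone too slow for the seven-membered closure to compete.
- Fallback (known chemistry, same bond closed): it sets out from 4 and comes back at 6.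
  - 3-Methylbut-2-enal is epoxidised (H2O2, NaOH, MeOH, Weitz–Scheffer epoxidation) to 3,3-dimethyloxirane-2-carbaldehyde F1.
  - The phenoxide of 4 (K2CO3, DMF) opens F1 at the carbon next to the formyl group. The β-hydroxy aldehyde then loses water to give 2-(2-acetyl-4,5-dimethoxyphenoxy)-3-methylbut-2-enal F2. This is the known conversion of α,β-epoxy carbonyl compounds into α-aryloxy enones.
  - An intramolecular aldol condensation of the acetyl methyl group on the formyl group (piperidine, AcOH, toluene, reflux) closes the same carbon–carbon bond as a double bond. It gives 7,8-dimethoxy-2-(propan-2-ylidene)-1-benzoxepin-5(2H)-one F3.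
  - 1,4-Reduction of the enone with [(Ph3P)CuH]6 in toluene gives 6.

2. Step 5.
- What may go wrong: slow addition to the electron-rich, doubly ortho-alkoxylated aldehyde, reversal by retro-aldol on warming, or loss of water from the very electron-rich benzylic aldol.
- Fallback (acylation in place of aldol and oxidation): it sets out from 10 and comes back at 13, so step 6 falls away.
  - Pinnick oxidation (NaClO2, NaH2PO4, large excess of 2-methylbut-2-ene, t-BuOH/H2O) gives 7-methoxy-2,2-dimethyl-5-(3-methylbut-2-enyloxy)-2H-chromene-6-carboxylic acid F4.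
  - 1-Chloro-N,N,2-trimethylpropenylamine in CH2Cl2 converts it under neutral conditions into the acid chloride F5.
  - C-acylation of lithium enolate 11 (two equivalents, THF, −78 °C) gives 13.

3. Step 7.
- What may go wrong: loss of the prenyl group as isoprene by a retro-ene process, arrest or diversion at the dienone stage, retro-Claisen cleavage of the diketone at 200 °C, or incomplete dehydration of the hemiketal.
- Fallback (rearrangement moved to the robust aldehyde, ring C closed cold): it sets out from 10 and comes back at 16.
  - Heating 10 in PhNEt2 at 200 °C gives 5-hydroxy-7-methoxy-2,2-dimethyl-8-(3-methylbut-2-enyl)-2H-chromene-6-carbaldehyde F6.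
  - TBSOTf and 2,6-lutidine give its silyl ether F7.
  - Aldol addition of enolate 11 gives the silylated aldol adduct F8, and IBX gives the silylated diketone F9.
  - TBAF in THF frees 16, which closes to 17 at room temperature. Hemiketal 17 is dehydrated separately by MsCl and Et3N (E1cB) to 18.

Further compounds
F1 | step 2 | 3,3-dimethyloxirane-2-carbaldehyde (racemic) | CC1(C)OC1C=O
F2 | step 2 | 2-(2-acetyl-4,5-dimethoxyphenoxy)-3-methylbut-2-enal | CC(=O)c1cc(OC)c(OC)cc1OC(C=O)=C(C)C
F3 | step 2 | 7,8-dimethoxy-2-(propan-2-ylidene)-1-benzoxepin-5(2H)-one | COc1cc2OC(=C(C)C)C=CC(=O)c2cc1OC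
F4 | step 5 | 7-methoxy-2,2-dimethyl-5-(3-methylbut-2-enyloxy)-2H-chromene-6-carboxylic acid | OC(=O)c1c(OCC=C(C)C)c2C=CC(C)(C)Oc2cc1OC
F5 | step 5 | 7-methoxy-2,2-dimethyl-5-(3-methylbut-2-enyloxy)-2H-chromene-6-carbonyl chloride | O=C(Cl)c1c(OCC=C(C)C)c2C=CC(C)(C)Oc2cc1OC
F6 | step 7 | 5-hydroxy-7-methoxy-2,2-dimethyl-8-(3-methylbut-2-enyl)-2H-chromene-6-carbaldehyde | O=Cc1c(O)c2C=CC(C)(C)Oc2c(CC=C(C)C)c1OC
F7 | step 7 | 5-(tert-butyldimethylsilyloxy)-7-methoxy-2,2-dimethyl-8-(3-methylbut-2-enyl)-2H-chromene-6-carbaldehyde | O=Cc1c(O[Si](C)(C)C(C)(C)C)c2C=CC(C)(C)Oc2c(CC=C(C)C)c1OC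
F8 | step 7 | silylated aldol adduct of 6 and F7 (diastereomer mixture) | OC(c1c(O[Si](C)(C)C(C)(C)C)c2C=CC(C)(C)Oc2c(CC=C(C)C)c1OC)C1CC(=C(C)C)Oc2cc(OC)c(OC)cc2C1=O
F9 | step 7 | silylated 1,3-diketone (racemic) | O=C(c1c(O[Si](C)(C)C(C)(C)C)c2C=CC(C)(C)Oc2c(CC=C(C)C)c1OC)C1CC(=C(C)C)Oc2cc(OC)c(OC)cc2C1=O
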